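**Retrosynthetic overview**

1. The (E,E)-phenyldiene is made last by Horner–Wadsworth–Emmons olefination of a side-chain aldehyde, which is unmasked from a terminal alkene by ozonolysis.
2. The 1,2-dioxane is the second ring: a tertiary hydroperoxide (perhydrolysis of a 2,2-disubstituted epoxide with inversion; the freed CH2OH is later reduced to the methyl group) adds 6-exo to a butenolide, which enforces the cis ring fusion.
3. The γ-lactone is the first ring (key step): a one-flask palladium SN2′ carbonylation and silver cyclisation of a tertiary propargylic carbonate forms the bond from the lactone carbonyl carbon to its α-carbon and the bond from the ring oxygen to the methyl-bearing quaternary carbon.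
4. Enabling feature: in the five-membered lactone the α-CH2, the peroxide-bearing CH and the O-bearing quaternary carbon form a three-carbon unit that maps onto a propargyl/allenyl triad. A carboxyl group can therefore be attached at one end and closed through oxygen onto the other, and the α,β-double bond left behind is the acceptor the peroxide needs.
5. Stereocentres: the quaternary lactone carbon comes from (S)-2-methylglycidol by centre-to-axis-to-centre transfer; the peroxide-bearing quaternary carbon from hydroxyl-directed epoxidation followed by inversion; the ring-fusion CH from the cyclisation.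

Key step: step 7

Remark: compounds 1, 2, 5 and 20 are taken as commercial. In the Why lines C1–C6 mean the lactone carbonyl carbon, its α-carbon, the ring-fusion CH, the quaternary lactone carbon, the dioxane CH2 and the quaternary peroxide carbon.

**Route**

Step 1
Reactants: 1 7-bromohept-1-ene; 2 2,3-dibromoprop-1-ene
Product: 4 2-bromodeca-1,9-diene, via hept-6-en-1-ylmagnesium bromide 3 (not isolated)
Conditions: Mg, THF, 40 °C; then 2, CuI (5 mol %), THF, −20 → 25 °C
Reagents that add atoms: none
Why: Copper-catalysed coupling of the primary Grignard reagent with the allylic bromide of 2 leaves the vinylic bromide untouched and gives the 2-bromoalk-1-ene; no stereocentre is formed.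

Step 2
Reactants: 4 2-bromodeca-1,9-diene; 5 [(2S)-2-methyloxiran-2-yl]methanol
Product: 7 (2R)-2-methyl-4-methylidenedodec-11-ene-1,2-diol, via deca-1,9-dien-2-ylmagnesium bromide 6 (not isolated)
Conditions: 4 (2.5 equiv), Mg, THF, 50 °C; CuI (10 mol %), then 5, THF, −30 → 0 °C; aq NH4Cl
Reagents that add atoms: none
Why: Copper-catalysed epoxide opening by the alkenyl Grignard reagent occurs at the CH2 terminus (one equivalent is consumed by the free hydroxyl), so the quaternary carbinol keeps its geometry and is R only through the change in substituent priority.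

Step 3
Reactants: 7 (2R)-2-methyl-4-methylidenedodec-11-ene-1,2-diol
Product: 8 (2R)-2-hydroxy-2-methyl-4-methylidenedodec-11-enal
Conditions: SO3·pyridine, DMSO, i-Pr2NEt, CH2Cl2, 0 °C
Reagents that add atoms: none
Why: Parikh–Doering oxidation converts the primary alcohol of the 1,2-diol into the aldehyde without glycol cleavage, and the fully substituted α-carbon cannot epimerise.

Step 4
Reactants: 8 (2R)-2-hydroxy-2-methyl-4-methylidenedodec-11-enal
Product: 9 (3R)-3-methyl-5-methylidenetridec-12-en-1-yn-3-ol
Conditions: dimethyl (1-diazo-2-oxopropyl)phosphonate, K2CO3, MeOH, 0 → 25 °C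
Reagents that add atoms: dimethyl (1-diazo-2-oxopropyl)phosphonate COP(=O)(OC)C(=[N+]=[N-])C(C)=O
Why: Ohira–Bestmann (Seyferth–Gilbert) homologation turns the aldehyde into the terminal alkyne under mild carbonate conditions and gives the tertiary propargylic alcohol with unchanged configuration.

Step 5
Reactants: 9 (3R)-3-methyl-5-methylidenetridec-12-en-1-yn-3-ol
Product: 10 (2R)-2-methyl-1-[(2R)-2-(oct-7-en-1-yl)oxiran-2-yl]but-3-yn-2-ol
Conditions: VO(acac)2 (5 mol %), t-BuOOH (1.5 equiv, decane solution), CH2Cl2, 0 → 25 °C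
Reagents that add atoms: tert-butyl hydroperoxide CC(C)(C)OO
Why: Hydroxyl-directed epoxidation of the homoallylic 1,1-disubstituted alkene through a chair-like vanadate ester (methyl equatorial, slim ethynyl axial, oxygen delivered on the side of the axial group) should give the (2R)-epoxide, while the remote monosubstituted alkene is not directed and stays.

Step 6
Reactants: 10 (2R)-2-methyl-1-[(2R)-2-(oct-7-en-1-yl)oxiran-2-yl]but-3-yn-2-ol
Product: 11 tert-butyl (2R)-2-methyl-1-[(2R)-2-(oct-7-en-1-yl)oxiran-2-yl]but-3-yn-2-yl carbonate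
Conditions: LiN(SiMe3)2 (1.05 equiv), THF, −78 °C; Boc2O, −78 → 0 °C
Reagents that add atoms: di-tert-butyl dicarbonate CC(C)(C)OC(=O)OC(=O)OC(C)(C)C
Why: O-acylation of the lithium alkoxide (formed in preference to deprotonation of the less acidic alkyne C–H) installs the carbonate leaving group for the key step without touching either stereocentre.

Step 7
Reactants: 11 tert-butyl (2R)-2-methyl-1-[(2R)-2-(oct-7-en-1-yl)oxiran-2-yl]but-3-yn-2-yl carbonate
Product: 13 (5S)-5-methyl-5-{[(2R)-2-(oct-7-en-1-yl)oxiran-2-yl]methyl}furan-2(5H)-one, via allenoic acid 12 (not isolated)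
Conditions: Pd(PPh3)4 (5 mol %), CO (1 atm), NaHCO3 (1.5 equiv), THF/H2O 10:1, 25 °C; then AgNO3 (20 mol %), 25 °C, same flask
Reagents that add atoms: carbon monoxide [C-]#[O+]; water O
Why: Zerovalent palladium ionises the propargylic carbonate by anti SN2′ attack at the alkyne terminus, CO inserts into the allenyl–palladium bond (C1–C2 bond) and water releases the allenoic acid 12, one carboxyl oxygen of which then adds to the silver-activated allene terminus (O–C4 bond). The closest known reaction type is the palladium-catalysed carbonylation of propargylic carbonates or mesylates to 2,3-allenoic acids followed by AgNO3-catalysed cyclisation to butenolides. The lactone ring closes by 5-endo-trig attack of oxygen on the methyl-bearing allene carbon. The quaternary stereocentre is set by centre-to-axis-to-centre chirality transfer (anti SN2′, retentive CO insertion, oxygen delivered in the plane of the carboxyl group), a net inversion that turns the (R)-carbinol into the (5S)-butenolide. The step needs SN2′ rather than direct substitution and survival of the acid-labile epoxide and the terminal alkene; the unhindered alkyne terminus, the bicarbonate buffer and the neutral room-temperature conditions should secure this.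

Step 8
Reactants: 13 (5S)-5-methyl-5-{[(2R)-2-(oct-7-en-1-yl)oxiran-2-yl]methyl}furan-2(5H)-one
Product: 15 (3S,4aS,7aS)-3-(hydroxymethyl)-4a-methyl-3-(oct-7-en-1-yl)tetrahydro-3H-furo[3,2-c][1,2]dioxin-6(4H)-one, via hydroxy hydroperoxide 14 (not isolated)
Conditions: H2O2 (anhydrous, in Et2O, 10 equiv), H3PMo12O40 (2 mol %), 25 °C; water wash; then Et2NH (0.5 equiv), CF3CH2OH, 25 °C
Reagents that add atoms: hydrogen peroxide OO
Why: Molybdenum-catalysed perhydrolysis opens the 2,2-disubstituted epoxide at the tertiary carbon with inversion to give the (S)-hydroperoxide 14, whose peroxy anion (more acidic and more nucleophilic than the primary alcohol) closes the 1,2-dioxane by 6-exo-trig oxa-Michael addition to C3, the cis ring fusion being the only geometry the tether allows.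

Step 9
Reactants: 15 (3S,4aS,7aS)-3-(hydroxymethyl)-4a-methyl-3-(oct-7-en-1-yl)tetrahydro-3H-furo[3,2-c][1,2]dioxin-6(4H)-one
Product: 16 O-{[(3S,4aS,7aS)-4a-methyl-3-(oct-7-en-1-yl)-6-oxohexahydro-3H-furo[3,2-c][1,2]dioxin-3-yl]methyl} O-(pentafluorophenyl) carbonothioate
Conditions: C6F5OC(S)Cl, pyridine, CH2Cl2, 0 → 25 °C
Reagents that add atoms: O-(pentafluorophenyl) carbonochloridothioate S=C(Cl)Oc1c(F)c(F)c(F)c(F)c1F
Why: Thioacylation of the primary alcohol gives the Barton–McCombie precursor, the pentafluorophenyl thionocarbonate being chosen because it fragments to primary radicals already at 80 °C.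

Step 10
Reactants: 16 O-{[(3S,4aS,7aS)-4a-methyl-3-(oct-7-en-1-yl)-6-oxohexahydro-3H-furo[3,2-c][1,2]dioxin-3-yl]methyl} O-(pentafluorophenyl) carbonothioate
Product: 17 (3S,4aS,7aS)-3,4a-dimethyl-3-(oct-7-en-1-yl)tetrahydro-3H-furo[3,2-c][1,2]dioxin-6(4H)-one
Conditions: Bu3SnH (3 equiv, 0.3 M), AIBN (20 mol %), benzene, 80 °C
Reagents that add atoms: none
Why: Barton–McCombie deoxygenation converts the CH2O group into the C6 methyl group, the concentrated Bu3SnH being meant to reduce the primary radical faster than it can attack the neighbouring O–O bond; no stereocentre is touched.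

Step 11
Reactants: 17 (3S,4aS,7aS)-3,4a-dimethyl-3-(oct-7-en-1-yl)tetrahydro-3H-furo[3,2-c][1,2]dioxin-6(4H)-one
Product: 19 7-[(3S,4aS,7aS)-3,4a-dimethyl-6-oxohexahydro-3H-furo[3,2-c][1,2]dioxin-3-yl]heptanal, via ozonide 18 (not isolated)
Conditions: O3, CH2Cl2, −78 °C; then Me2S, −78 → 25 °C
Reagents that add atoms: ozone [O-][O+]=O
Why: Ozonolysis of the only remaining C=C bond with Me2S work-up, which does not reduce a dialkyl peroxide, gives the aldehyde.

Step 12
Reactants: 19 7-[(3S,4aS,7aS)-3,4a-dimethyl-6-oxohexahydro-3H-furo[3,2-c][1,2]dioxin-3-yl]heptanal; 20 diethyl [(2E)-3-phenylprop-2-en-1-yl]phosphonate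
Product: 22 plakortolide R, via lithiated phosphonate 21 (not isolated)
Conditions: 20, LiN(SiMe3)2, THF, −78 °C; then 19, −78 → 0 °C
Reagents that add atoms: none
Why: Horner–Wadsworth–Emmons olefination with the pre-formed allylic phosphonate anion should give the new disubstituted alkene E while the cinnamyl double bond stays E, and the stoichiometric anion at low temperature limits base contact with the β-peroxy lactone.

**Compound list**

1 | 7-bromohept-1-ene | C=CCCCCCBr | starting material
2 | 2,3-dibromoprop-1-ene | C=C(Br)CBr | starting material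
3 | hept-6-en-1-ylmagnesium bromide | C=CCCCCC[Mg]Br | intermediate
4 | 2-bromodeca-1,9-diene | C=C(Br)CCCCCCC=C | intermediate
5 | [(2S)-2-methyloxiran-2-yl]methanol ((S)-2-methylglycidol) | C[C@]1(CO)CO1 | starting material
6 | deca-1,9-dien-2-ylmagnesium bromide | C=C([Mg]Br)CCCCCCC=C | intermediate
7 | (2R)-2-methyl-4-methylidenedodec-11-ene-1,2-diol | C[C@](O)(CO)CC(=C)CCCCCCC=C | intermediate
8 | (2R)-2-hydroxy-2-methyl-4-methylidenedodec-11-enal | C[C@](O)(C=O)CC(=C)CCCCCCC=C | intermediate
9 | (3R)-3-methyl-5-methylidenetridec-12-en-1-yn-3-ol | C[C@](O)(C#C)CC(=C)CCCCCCC=C | intermediate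
10 | (2R)-2-methyl-1-[(2R)-2-(oct-7-en-1-yl)oxiran-2-yl]but-3-yn-2-ol | C[C@](O)(C#C)C[C@]1(CCCCCCC=C)CO1 | intermediate
11 | tert-butyl (2R)-2-methyl-1-[(2R)-2-(oct-7-en-1-yl)oxiran-2-yl]but-3-yn-2-yl carbonate | C[C@](OC(=O)OC(C)(C)C)(C#C)C[C@]1(CCCCCCC=C)CO1 | intermediate
12 | 4-methyl-5-[(2R)-2-(oct-7-en-1-yl)oxiran-2-yl]penta-2,3-dienoic acid, allene axis S (P helicity) | OC(=O)C([H])=[C@@]=C(C)C[C@]1(CCCCCCC=C)CO1 | intermediate
13 | (5S)-5-methyl-5-{[(2R)-2-(oct-7-en-1-yl)oxiran-2-yl]methyl}furan-2(5H)-one | O=C1C=C[C@](C)(C[C@]2(CCCCCCC=C)CO2)O1 | intermediate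
14 | (5S)-5-[(2S)-2-hydroperoxy-2-(hydroxymethyl)dec-9-en-1-yl]-5-methylfuran-2(5H)-one | O=C1C=C[C@](C)(C[C@@](OO)(CCCCCCC=C)CO)O1 | intermediate
15 | (3S,4aS,7aS)-3-(hydroxymethyl)-4a-methyl-3-(oct-7-en-1-yl)tetrahydro-3H-furo[3,2-c][1,2]dioxin-6(4H)-one | OC[C@]1(CCCCCCC=C)C[C@]2(C)OC(=O)C[C@@H]2OO1 | intermediate
16 | O-{[(3S,4aS,7aS)-4a-methyl-3-(oct-7-en-1-yl)-6-oxohexahydro-3H-furo[3,2-c][1,2]dioxin-3-yl]methyl} O-(pentafluorophenyl) carbonothioate | S=C(OC[C@]1(CCCCCCC=C)C[C@]2(C)OC(=O)C[C@@H]2OO1)Oc1c(F)c(F)c(F)c(F)c1F | intermediate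
17 | (3S,4aS,7aS)-3,4a-dimethyl-3-(oct-7-en-1-yl)tetrahydro-3H-furo[3,2-c][1,2]dioxin-6(4H)-one | C[C@]1(CCCCCCC=C)C[C@]2(C)OC(=O)C[C@@H]2OO1 | intermediate
18 | 3-{6-[(3S,4aS,7aS)-3,4a-dimethyl-6-oxohexahydro-3H-furo[3,2-c][1,2]dioxin-3-yl]hexyl}-1,2,4-trioxolane (ozonide, both configurations at the trioxolane carbon) | C[C@]1(CCCCCCC2OCOO2)C[C@]2(C)OC(=O)C[C@@H]2OO1 | intermediate
19 | 7-[(3S,4aS,7aS)-3,4a-dimethyl-6-oxohexahydro-3H-furo[3,2-c][1,2]dioxin-3-yl]heptanal | C[C@]1(CCCCCCC=O)C[C@]2(C)OC(=O)C[C@@H]2OO1 | intermediate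
20 | diethyl [(2E)-3-phenylprop-2-en-1-yl]phosphonate | CCOP(=O)(OCC)C/C=C/c1ccccc1 | starting material
21 | lithium (2E)-1-(diethoxyphosphoryl)-3-phenylprop-2-en-1-ide | [Li+].CCOP(=O)(OCC)[CH-]/C=C/c1ccccc1 | intermediate
22 | plakortolide R, (3S,4aS,7aS)-3,4a-dimethyl-3-[(7E,9E)-10-phenyldeca-7,9-dien-1-yl]tetrahydro-3H-furo[3,2-c][1,2]dioxin-6(4H)-one | C[C@]1(CCCCCC/C=C/C=C/c2ccccc2)C[C@]2(C)OC(=O)C[C@@H]2OO1 | target

**Step count and risks**

Total step count: 12. Longest linear sequence: 12 steps (1 → 22).

The three steps most likely to fail: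

Step 7 may lose configuration at the quaternary carbon if the allenylpalladium intermediate equilibrates before CO insertion, and the epoxide may be opened under the aqueous silver conditions. The fallback sets out from 11 and separates the two bond formations. Carbonylation in methanol (Pd(OAc)2, PPh3, CO, 25 °C) gives the isolated methyl allenoate F1. Iodolactonisation (I2, NaHCO3, MeCN/H2O) closes the ring through an iodonium ion instead of silver and gives the 4-iodobutenolide F2, with the methyl group leaving as iodomethane. Palladium-catalysed hydrodeiodination (Pd(PPh3)4, Bu3SnH, THF) comes back to the route at 13.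

Step 8 may go with partial ionisation at the tertiary carbon (loss of configuration), with attack at the CH2 terminus, or with competing conjugate addition of the new primary alcohol. The fallback sets out from 9 and replaces the epoxide by a Mukaiyama–Isayama hydroperoxysilylation. Alkynol 9 is converted with LiN(SiMe3)2 and Boc2O into the carbonate F3. The conditions of step 7 then give, through the allenoic acid F4, the butenolide F5. Co(thd)2 (thd = 2,2,6,6-tetramethylheptane-3,5-dionate), O2 and Et3SiH in 1,2-dichloroethane add to the 1,1-disubstituted alkene to give the triethylsilyl peroxide F6. HCl (cat.) in MeOH frees the hydroperoxide F7, and Et2NH in CF3CH2OH cyclises it. The route is rejoined at 17. This fallback delivers the methyl group directly and bypasses steps 5, 6, 8, 9 and 10, but it gives up control at the peroxide-bearing quaternary carbon, so the epimer F8 has to be separated by chromatography.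

Step 10 may suffer from slow fragmentation to the primary radical and from attack of that β-peroxy radical on the O–O bond (epoxide formation with ring opening). The fallback sets out from 15 and uses a weaker bond and a lower temperature. Tf2O and 2,6-lutidine in CH2Cl2 at −78 °C give the triflate F9. Bu4NI displaces it to give the iodide F10. Bu3SnH with Et3B and air in toluene at 0 °C reduces the C–I bond and comes back to the route at 17.

Further compounds
F1 | step 7 | methyl 4-methyl-5-[(2R)-2-(oct-7-en-1-yl)oxiran-2-yl]penta-2,3-dienoate, allene axis S | COC(=O)C([H])=[C@@]=C(C)C[C@]1(CCCCCCC=C)CO1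
F2 | step 7 | (5S)-4-iodo-5-methyl-5-{[(2R)-2-(oct-7-en-1-yl)oxiran-2-yl]methyl}furan-2(5H)-one | O=C1C=C(I)[C@](C)(C[C@]2(CCCCCCC=C)CO2)O1
F3 | step 8 | tert-butyl (3R)-3-methyl-5-methylidenetridec-12-en-1-yn-3-yl carbonate | C[C@](OC(=O)OC(C)(C)C)(C#C)CC(=C)CCCCCCC=C
F4 | step 8 | 4-methyl-6-methylidenetetradeca-2,3,13-trienoic acid, allene axis S | OC(=O)C([H])=[C@@]=C(C)CC(=C)CCCCCCC=C
F5 | step 8 | (5S)-5-methyl-5-(2-methylidenedec-9-en-1-yl)furan-2(5H)-one | O=C1C=C[C@](C)(CC(=C)CCCCCCC=C)O1
F6 | step 8 | (5S)-5-methyl-5-{2-methyl-2-[(triethylsilyl)peroxy]dec-9-en-1-yl}furan-2(5H)-one, both configurations at the peroxide carbon | O=C1C=C[C@](C)(CC(C)(OO[Si](CC)(CC)CC)CCCCCCC=C)O1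
F7 | step 8 | (5S)-5-(2-hydroperoxy-2-methyldec-9-en-1-yl)-5-methylfuran-2(5H)-one, both configurations at the peroxide carbon | O=C1C=C[C@](C)(CC(C)(OO)CCCCCCC=C)O1
F8 | step 8 | (3R,4aS,7aS)-3,4a-dimethyl-3-(oct-7-en-1-yl)tetrahydro-3H-furo[3,2-c][1,2]dioxin-6(4H)-one | C[C@@]1(CCCCCCC=C)C[C@]2(C)OC(=O)C[C@@H]2OO1
F9 | step 10 | [(3S,4aS,7aS)-4a-methyl-3-(oct-7-en-1-yl)-6-oxohexahydro-3H-furo[3,2-c][1,2]dioxin-3-yl]methyl trifluoromethanesulfonate | FC(F)(F)S(=O)(=O)OC[C@]1(CCCCCCC=C)C[C@]2(C)OC(=O)C[C@@H]2OO1
F10 | step 10 | (3S,4aS,7aS)-3-(iodomethyl)-4a-methyl-3-(oct-7-en-1-yl)tetrahydro-3H-furo[3,2-c][1,2]dioxin-6(4H)-one | IC[C@]1(CCCCCCC=C)C[C@]2(C)OC(=O)C[C@@H]2OO1
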